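**One step.** I began from a one-step world, D to X with no other step, and the noon run refused it at once, for at 10.0 min it read E at 58% against X at 7%.

| flask | D | remark | time |
|---|---|---|---|
| noon | 0.29 M | run made earlier |  |
| midnight | 0.66 M | run made earlier |  |
| flask | 0.44 M |  | 10 min |

| run | time / min | X / % | E / % |
|---|---|---|---|
| noon | 0.667 | 8 | 0 |
| noon | 2.00 | 14 | 14 |
| noon | 4.00 | 10 | 33 |
| noon | 5.00 | 14 | 35 |
| noon | 8.00 | 9 | 48 |
| noon | 10.0 | 7 | 58 |
| midnight | 1.50 | 10 | 9 |
| midnight | 3.00 | 10 | 22 |
| midnight | 5.00 | 7 | 34 |
| midnight | 6.00 | 8 | 33 |
| midnight | 8.00 | 7 | 39 |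
| midnight | 10.0 | 8 | 41 |

(readings scatter by 2 percentage points)

- ratio of X to E at 15 s
- ratio of X to E at 10 min
- which of X and E there is more of at 10 min



**Second step.** I added X to E, since the noon run showed X at 8% and E at 0% at 0.667 min. In a chain of first-order steps the fractions of the charge do not depend on the charge, but E at 10 min read 58% in the noon run and 41% in the midnight run.

**Balance of D.** So I wrote the balance of D, the one thing charged. What X and E did not hold at 10 min was 35.0% of the noon charge and 51.0% of the larger midnight charge. The readings did not say what stood in this unread share, so I left it open and turned to the ratio of X to E as read in the two runs.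

**Late split.** The runs read 0.121 and 0.195, but X stood at 7% and 8% under a scatter of 2 percentage points, so I pooled them into 0.152, which I call the late split, a selectivity: X over E at 10 min, as read and pooled over the two charges. The flask's charge of 0.44 M lay between the 0.29 M of the noon run and the 0.66 M of the midnight run, so I reckoned that ratio for the flask, with E ahead. At 15 s I committed to no ratio, since E at 0.667 min read 0%, within the scatter.

**The forecast.** The forecast gave 7 at 15 s and 0.15 at 10 min, and of the lead it said: “E leads clearly”.

**The result.** The flask gave 1.80 at 15 s and 0.154 at 10 min, with X at 7.55% and E at 49.1%.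

    D → G (k = 0.00847 /s)
    G ⇌ X (K = 1.23, k = 0.0180 /s)
    G ⇌ E (K = 89.5, k = 0.00869 /s)
    X ⇌ J (K = 1.32, k = 0.0131 /s)
    2 D → L (k = 0.00783 /M/s)

**Neighbour flask.** The neighbour flask, charged with 1.1 M of D and otherwise the same, held E at 37.0% at 10 min, and the late split of 0.152 turns that into X at 5.62%, beside the 5.53% that stood there. Its ratio was 0.149, while L, reckoned in the D it holds, stood at 45.4% against 26.8% in the flask.

The data are simulated with constants of no real substance.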